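The lactone is numbered O1, C2 (CO2Me), C3 (aryl), C4 (=CH-aryl), C5 (C=O). After removal of four phenol protecting groups, the retrosynthesis cuts O1-C5 (acyl bond), then C2-C3, then C3-C4, then C4=CH(aryl).
Enabling feature: on the five-membered lactone ring, C3(aryl)-C4(C5 carboxyl)=CH(aryl) is a 1,3-diaryl-2-carboxyallyl unit with two identical catechol aryl groups. The adjacent ring atom C2 is an oxygen-bearing carbon carrying CO2Me, which is a glyoxylate carbonyl carbon, so C2-C3 is an allylboration bond.
Forward, one protected aldehyde is used twice: olefination makes aryl-CH=C4 (as a cinnamate), conjugate borylation places boron on that benzylic carbon, and aldol/elimination adds C3 with its aryl.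
Allylboration of methyl glyoxylate then joins C2-C3 with allyl transposition; the only ring closes last by O1-C5 lactonisation, and debenzylation follows.
Stereochemistry: the chiral copper catalyst of the conjugate borylation sets one C-B stereocentre. That centre is consumed in the allylboration chair and relayed into C2 (S), C3 (R) and the Z-benzylidene, while the cis relation comes from the alkene geometry of the allylboronate.
Key step: step 5

Abbreviations: Bpin or pinacolboryl = 4,4,5,5-tetramethyl-1,3,2-dioxaborolan-2-yl; C-alpha = the boron-bearing carbon of the allylboronate, which becomes the benzylidene CH.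
Assumption: the ligand enantiomer written in step 2 is taken to give the (S)-configured benzylic boronate. The sense is confirmed on the first batch (oxidation of an aliquot with retention, then chiroptical correlation), and the equally available mirror-image ligand is used if the opposite sense is found.
Remark: methyl glyoxylate is sold in oligomeric form or in solution and is distilled to the monomer immediately before use.

Step 1
Reactants: 1 3,4-bis(benzyloxy)benzaldehyde; 2 trimethyl phosphonoacetate
Product: 3 methyl (E)-3-[3,4-bis(benzyloxy)phenyl]acrylate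
Conditions: LiCl, DBU, MeCN, 0 °C to rt
Reagents that add atoms: none
Why: Horner-Wadsworth-Emmons olefination of an aromatic aldehyde with a stabilised phosphonate under mild LiCl/amine conditions is reliably E-selective and leaves the benzyl ethers and the methyl ester untouched.

Step 2
Reactants: 3 methyl (E)-3-[3,4-bis(benzyloxy)phenyl]acrylate
Product: 4 methyl (S)-3-[3,4-bis(benzyloxy)phenyl]-3-(pinacolboryl)propanoate
Conditions: CuCl (3 mol%), NaOt-Bu (4 mol%), (R)-1-[(S)-2-(diphenylphosphino)ferrocenyl]ethyldicyclohexylphosphine (3.5 mol%), B2pin2, MeOH (2 equiv), THF, rt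
Reagents that add atoms: bis(pinacolato)diboron, CC1(C)OB(OC1(C)C)B1OC(C)(C)C(C)(C)O1
Why: In this copper-catalysed enantioselective conjugate borylation of an (E)-cinnamate, the ligated copper boryl adds to one enantiotopic face of the beta-carbon and methanol protonates the copper enolate, so the chiral bisphosphine alone sets the (S) C-B stereocentre, the only externally induced stereocentre of the route.

Step 3
Reactants: 4 methyl (S)-3-[3,4-bis(benzyloxy)phenyl]-3-(pinacolboryl)propanoate; 1 3,4-bis(benzyloxy)benzaldehyde
Product: 6 methyl (3S)-2-{[3,4-bis(benzyloxy)phenyl](hydroxy)methyl}-3-[3,4-bis(benzyloxy)phenyl]-3-(pinacolboryl)propanoate (mixture at C2 and at the carbinol carbon; carried on crude), via lithium enolate 5 (not isolated)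
Conditions: LiN(i-Pr)2, THF, -78 °C; then 1, -78 °C; AcOH quench at -78 °C
Reagents that add atoms: lithium diisopropylamide, [Li]N(C(C)C)C(C)C (supplies only the lithium of 5; nothing from it remains in 6)
Why: In this lithium ester enolate aldol addition the hindered amide removes the ester alpha-proton kinetically and tolerates pinacol boronates (as in Matteson homologations run with the same base in situ), the C-B centre is not touched, and the two new centres need no control because both are erased in step 4.

Step 4
Reactants: 6 methyl (3S)-2-{[3,4-bis(benzyloxy)phenyl](hydroxy)methyl}-3-[3,4-bis(benzyloxy)phenyl]-3-(pinacolboryl)propanoate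
Product: 8 methyl (E)-3-[3,4-bis(benzyloxy)phenyl]-2-{(R)-[3,4-bis(benzyloxy)phenyl](pinacolboryl)methyl}acrylate (alkene aryl trans to CO2Me and cis to the CH(Bpin) carbon; purified to geometric homogeneity and stored cold), via acetate 7 (not isolated)
Conditions: Ac2O, Et3N, DMAP (cat.), CH2Cl2, 0 °C; then DBU, 0 °C to rt
Reagents that add atoms: acetic anhydride, CC(=O)OC(C)=O (acetyl group of 7; lost again on the way to 8)
Why: O-Acetylation followed by amine-promoted E1cB elimination sends all diastereomers through the same ester enolate and should give the conjugated E-alkene, in which the ester stays coplanar and the CH(Bpin) hydrogen turns towards the cis aryl, while DBU at or below room temperature is too weak to deprotonate the C-B carbon, so its configuration is kept and only the descriptor changes from S to R through the CIP ranking.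

Step 5
Reactants: 8 methyl (E)-3-[3,4-bis(benzyloxy)phenyl]-2-{(R)-[3,4-bis(benzyloxy)phenyl](pinacolboryl)methyl}acrylate; 9 methyl glyoxylate
Product: 11 dimethyl (2S,3R,4Z)-3-[3,4-bis(benzyloxy)phenyl]-4-{[3,4-bis(benzyloxy)phenyl]methylidene}-2-hydroxypentanedioate, via pinacol borate 10 (not isolated)
Conditions: 9 (3 equiv, freshly distilled monomer), 4 Å molecular sieves, toluene, 40 °C, no base; then aq. NaH2PO4/Na2HPO4 (pH 7), rt
Reagents that add atoms: none
Why: The aldehyde oxygen of 9 binds the boron of 8 and C2-C3 forms on the allyl face that carries boron through a closed six-membered chair (B, O, C2, C3, C4, C-alpha), while the double bond moves to C4=CH(aryl) and the C-B stereocentre is consumed; this combines the known allylboration of aldehydes by 2-alkoxycarbonyl allylboronates with the known 1,3-chirality transfer from alpha-substituted allylboronates whose gamma-substituent is cis to the boron-bearing carbon. No ring of the product closes in this step, since the chair exists only in the transition state and the lactone is left to step 6. C3 (R) is fixed by the allyl face that reacts, and that face is dictated by the (R) C-B centre once the alpha-hydrogen sits inside and the alpha-aryl outside (equatorial), because the other rotamer would press the two aryl groups of the U-shaped allyl unit together in a 1,3-diaxial contact. C2 (S) follows from the equatorial CO2Me of the glyoxylate facing the axial gamma-aryl, which is the syn addition that later appears as the cis-2,3 lactone. The equatorial alpha-aryl ends up trans to C3 and cis to C5, which is the Z-benzylidene. The step needs the alpha-aryl-equatorial chair to win over the alpha-aryl-axial chair; leakage through the latter would give the E-alkene with the mirror-image ring centres, a separable diastereomer and not the enantiomer, and the high electrophilicity of 9 should let the crowded, ester-deactivated boronate react without Lewis acid or base.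

Step 6
Reactants: 11 dimethyl (2S,3R,4Z)-3-[3,4-bis(benzyloxy)phenyl]-4-{[3,4-bis(benzyloxy)phenyl]methylidene}-2-hydroxypentanedioate
Product: 12 methyl (2S,3R,4Z)-3-[3,4-bis(benzyloxy)phenyl]-4-{[3,4-bis(benzyloxy)phenyl]methylidene}-5-oxooxolane-2-carboxylate (cis-2,3 lactone)
Conditions: p-TsOH·H2O (10 mol%), CH2Cl2, rt, dark
Reagents that add atoms: none
Why: Acid-catalysed lactonisation (5-exo-trig attack of the C2 hydroxyl on the C5 methyl ester with loss of methanol) closes the only ring without breaking a bond at C2, C3 or the alkene, and base is avoided because it would epimerise C2 and could move the double bond into the ring.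

Step 7
Reactants: 12 methyl (2S,3R,4Z)-3-[3,4-bis(benzyloxy)phenyl]-4-{[3,4-bis(benzyloxy)phenyl]methylidene}-5-oxooxolane-2-carboxylate
Product: 14 methyl (2S,3R,4Z)-3-(3,4-dihydroxyphenyl)-4-[(3,4-dihydroxyphenyl)methylidene]-5-oxooxolane-2-carboxylate (CNP0143432.1), via bis(chlorodioxaborole) 13 (not isolated)
Conditions: BCl3 (excess), C6HMe5 (excess), CH2Cl2, -78 °C, dark; then THF/aq. NaH2PO4/Na2HPO4 (pH 7), -78 °C to 0 °C
Reagents that add atoms: boron trichloride, ClB(Cl)Cl (boron and chlorine of 13; nothing from it remains in 14)
Why: Lewis-acid cleavage of aryl benzyl ethers with BCl3 and pentamethylbenzene as a non-basic benzyl cation scavenger runs at -78 °C, spares the methyl ester, the lactone and the trisubstituted alkene that hydrogenolysis would reduce, and the boron-bound catechols are released by neutral hydrolysis, so no stereochemical element is disturbed.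

Compound list
1 | 3,4-bis(benzyloxy)benzaldehyde | O=Cc1ccc(OCc2ccccc2)c(OCc2ccccc2)c1 | starting material
2 | trimethyl phosphonoacetate | COC(=O)CP(=O)(OC)OC | starting material
3 | methyl (E)-3-[3,4-bis(benzyloxy)phenyl]acrylate | COC(=O)/C=C/c1ccc(OCc2ccccc2)c(OCc2ccccc2)c1 | intermediate
4 | methyl (S)-3-[3,4-bis(benzyloxy)phenyl]-3-(pinacolboryl)propanoate | COC(=O)C[C@H](B1OC(C)(C)C(C)(C)O1)c1ccc(OCc2ccccc2)c(OCc2ccccc2)c1 | intermediate
5 | lithium enolate of 4 (enolate geometry not defined, C-B centre unchanged) | COC(O[Li])=C[C@H](B1OC(C)(C)C(C)(C)O1)c1ccc(OCc2ccccc2)c(OCc2ccccc2)c1 | intermediate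
6 | methyl (3S)-2-{[3,4-bis(benzyloxy)phenyl](hydroxy)methyl}-3-[3,4-bis(benzyloxy)phenyl]-3-(pinacolboryl)propanoate, mixture at C2 and the carbinol carbon | COC(=O)C(C(O)c1ccc(OCc2ccccc2)c(OCc2ccccc2)c1)[C@H](B1OC(C)(C)C(C)(C)O1)c1ccc(OCc2ccccc2)c(OCc2ccccc2)c1 | intermediate
7 | O-acetate of 6 | COC(=O)C(C(OC(C)=O)c1ccc(OCc2ccccc2)c(OCc2ccccc2)c1)[C@H](B1OC(C)(C)C(C)(C)O1)c1ccc(OCc2ccccc2)c(OCc2ccccc2)c1 | intermediate
8 | methyl (E)-3-[3,4-bis(benzyloxy)phenyl]-2-{(R)-[3,4-bis(benzyloxy)phenyl](pinacolboryl)methyl}acrylate | COC(=O)/C(=C/c1ccc(OCc2ccccc2)c(OCc2ccccc2)c1)[C@H](B1OC(C)(C)C(C)(C)O1)c1ccc(OCc2ccccc2)c(OCc2ccccc2)c1 | intermediate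
9 | methyl glyoxylate | COC(=O)C=O | starting material
10 | O-pinacolboryl ether (borate) of 11 | COC(=O)[C@@H](OB1OC(C)(C)C(C)(C)O1)[C@H](c1ccc(OCc2ccccc2)c(OCc2ccccc2)c1)/C(=C/c1ccc(OCc2ccccc2)c(OCc2ccccc2)c1)C(=O)OC | intermediate
11 | dimethyl (2S,3R,4Z)-3-[3,4-bis(benzyloxy)phenyl]-4-{[3,4-bis(benzyloxy)phenyl]methylidene}-2-hydroxypentanedioate | COC(=O)[C@@H](O)[C@H](c1ccc(OCc2ccccc2)c(OCc2ccccc2)c1)/C(=C/c1ccc(OCc2ccccc2)c(OCc2ccccc2)c1)C(=O)OC | intermediate
12 | methyl (2S,3R,4Z)-3-[3,4-bis(benzyloxy)phenyl]-4-{[3,4-bis(benzyloxy)phenyl]methylidene}-5-oxooxolane-2-carboxylate | COC(=O)[C@H]1OC(=O)/C(=C\c2ccc(OCc3ccccc3)c(OCc3ccccc3)c2)[C@H]1c1ccc(OCc2ccccc2)c(OCc2ccccc2)c1 | intermediate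
13 | lactone with both catechols bound as 2-chloro-1,3,2-benzodioxaboroles | COC(=O)[C@H]1OC(=O)/C(=C\c2ccc3OB(Cl)Oc3c2)[C@H]1c1ccc2OB(Cl)Oc2c1 | intermediate
14 | methyl (2S,3R,4Z)-3-(3,4-dihydroxyphenyl)-4-[(3,4-dihydroxyphenyl)methylidene]-5-oxooxolane-2-carboxylate | COC(=O)[C@H]1OC(=O)/C(=C\c2ccc(O)c(O)c2)[C@H]1c1ccc(O)c(O)c1 | target

Total step count: 7. Longest linear sequence: 7 steps (1 to 14).

Steps most likely to fail

Step 5. The crowded, ester-deactivated pinacol boronate may add too slowly. Protodeboronation, a 1,3-boron shift (which racemises this constitutionally symmetric allyl unit) or leakage through the chair with the alpha-aryl axial could then compete.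
- The fallback changes the boron reagent instead of forcing the pinacol ester.
- Setting out from 8, KHF2 in MeOH/H2O gives the potassium (R,E)-allyltrifluoroborate F1.
- BF3·OEt2 in CH2Cl2 at -78 °C, in the presence of 9, strips one fluoride to give the allyldifluoroborane F2.
- F2 adds through the same closed chair at low temperature, as is known for allyl- and crotyltrifluoroborates. The small fluorine ligands remove the clash between dioxaborolane methyl groups and an equatorial alpha-substituent.
- The difluoroboryl ether F3 is hydrolysed on buffered work-up, and the route is rejoined at 11.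

Step 4. The elimination may show incomplete geometric control, enantiopurity may erode through reversible deprotonation at the C-B carbon, or boron may be lost during prolonged exposure to the amine.
- The fallback builds the trisubstituted alkene by olefination instead of elimination.
- Setting out from 1 and 2, Knoevenagel condensation (piperidine, AcOH, toluene, water separator) gives the phosphonoacrylate F4.
- Conjugate borylation with the catalyst system of step 2 (ligand enantiomer chosen by the same check) gives the beta-boryl phosphonoacetate F5.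
- Horner-Wadsworth-Emmons reaction of F5 with a second portion of 1 (LiCl, DBU, MeCN, 0 °C) should place the aryl trans to CO2Me, and the route is rejoined at 8.

Step 3. The amide base, the enolate oxygen or the aldolate oxygen may complex with boron. Deprotonation at the benzylic C-B position could also compete, as could retro-aldol cleavage or loss of pinacol on handling.
- The fallback avoids the lithium enolate altogether by a copper-catalysed three-component borylative aldol reaction.
- Setting out from 3 and 1, it uses CuCl, NaOt-Bu, the ligand of step 2 and B2pin2 in THF without methanol, with slow addition of 1.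
- The copper enolate born in the enantioselective conjugate borylation is intercepted by the aldehyde, and the copper aldolate is turned over by B2pin2 to the O-pinacolboryl aldol ether F6.
- F6 is hydrolysed on work-up, and the route is rejoined at 6.

Further compounds
F1 | step 5 | potassium (R,E)-{1,3-bis[3,4-bis(benzyloxy)phenyl]-2-(methoxycarbonyl)prop-2-en-1-yl}trifluoroborate | [K+].COC(=O)/C(=C/c1ccc(OCc2ccccc2)c(OCc2ccccc2)c1)[C@H]([B-](F)(F)F)c1ccc(OCc2ccccc2)c(OCc2ccccc2)c1
F2 | step 5 | methyl (E)-3-[3,4-bis(benzyloxy)phenyl]-2-{(R)-[3,4-bis(benzyloxy)phenyl](difluoroboryl)methyl}acrylate | COC(=O)/C(=C/c1ccc(OCc2ccccc2)c(OCc2ccccc2)c1)[C@H](B(F)F)c1ccc(OCc2ccccc2)c(OCc2ccccc2)c1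
F3 | step 5 | O-difluoroboryl ether of 11 | COC(=O)[C@@H](OB(F)F)[C@H](c1ccc(OCc2ccccc2)c(OCc2ccccc2)c1)/C(=C/c1ccc(OCc2ccccc2)c(OCc2ccccc2)c1)C(=O)OC
F4 | step 4 | methyl (E)-3-[3,4-bis(benzyloxy)phenyl]-2-(dimethoxyphosphoryl)acrylate (aryl trans to phosphorus) | COC(=O)/C(=C\c1ccc(OCc2ccccc2)c(OCc2ccccc2)c1)P(=O)(OC)OC
F5 | step 4 | methyl (3R)-3-[3,4-bis(benzyloxy)phenyl]-2-(dimethoxyphosphoryl)-3-(pinacolboryl)propanoate (mixture at C2; same spatial arrangement at C-B as in 4) | COC(=O)C(P(=O)(OC)OC)[C@H](B1OC(C)(C)C(C)(C)O1)c1ccc(OCc2ccccc2)c(OCc2ccccc2)c1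
F6 | step 3 | O-pinacolboryl ether of 6 | COC(=O)C(C(OB1OC(C)(C)C(C)(C)O1)c1ccc(OCc2ccccc2)c(OCc2ccccc2)c1)[C@H](B1OC(C)(C)C(C)(C)O1)c1ccc(OCc2ccccc2)c(OCc2ccccc2)c1
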